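Assumption: 1 and 2 are bought as catalogue compounds (2 as the E isomer, a flavour substance). Labels used below: C7/C8 = benzylic/methyl-bearing carbon of the propenyl unit, O4' = catechol oxygen para to CHO and next to OMe, O3' = the other catechol oxygen. In the benzodioxine names C8 becomes C2 and C7 becomes C3.

## Retrosynthetic overview
1. All atoms come from 1 (5-hydroxyvanillin), 2 ((E)-4-propenylsyringol), MeI and Ph3P=CHCHO. Both arenes are bought, and the target is the trans-(2S,3S)-benzodioxane.
2. Key disconnection: both C–O bonds of the dioxane ring are cut at once, leading back to o-quinone 3 (oxidised 1) and 2.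
3. Only the dioxane ring is built. C8–O4' forms first under catalyst control and sets the absolute configuration, giving p-quinone methide 4. C7–O3' then closes by 1,6-addition under substrate control and sets trans, giving 5.
4. The periphery follows: phenol O–CH3 (5 to 6), then the enal C=C (6 to 7).

## Route

Step 1
Reactants: 1 5-hydroxyvanillin (3,4-dihydroxy-5-methoxybenzaldehyde); 2 (E)-4-propenylsyringol (2,6-dimethoxy-4-[(E)-prop-1-enyl]phenol)
Product: 5 (2S,3S)-3-(4-hydroxy-3,5-dimethoxyphenyl)-8-methoxy-2-methyl-2,3-dihydro-1,4-benzodioxine-6-carbaldehyde, via o-quinone 3 (not isolated), via p-quinone methide 4 (not isolated)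
Conditions: (a) 1 (1.3 equiv), Ag2O (1.5 equiv), Na2SO4, CH2Cl2, −20 °C, 15 min, cold filtration through Celite under Ar; (b) filtrate added over 2 h to 2 (1.0 equiv), 3,3'-bis(2,4,6-triisopropylphenyl)-1,1'-binaphthyl-2,2'-diyl hydrogen phosphate (C50H57O4P, 10 mol %, the enantiomer that delivers the S configuration at C8), 4 Å MS, toluene/CH2Cl2, −70 °C to −30 °C
Reagents that add atoms: none
Why: Proposed new method: the bifunctional chiral phosphoric acid holds 3 and 2 together (P–OH to the more basic O3' carbonyl, which is the doubly vinylogous ester carbonyl of the OMe group, and P=O to the phenol OH of 2), so that proton-coupled electron transfer or an asynchronous polar attack joins C8 to O4' (the site of highest spin density of the semiquinone, whose ortho and para carbons are all substituted, as in the natural 8-O-4' radical coupling) on the Si face of C8 inside the chiral pocket and sets C8 as S, after which the freed O3'–H adds 1,6 to p-quinone methide 4 through a chair-like transition state with aryl and methyl pseudo-equatorial (reversible under the acid, hence also thermodynamically trans) and sets C7 as S; the closest known reaction types are the racemic Ag2O cross-coupling of 3-methoxycatechols with 4-propenylsyringol to trans-benzodioxanes of this regiochemistry, chiral-phosphoric-acid-catalysed formal cycloadditions of hydroxystyrenes with quinone derivatives that run through a quinone methide, and organocatalytic enantioselective inverse-electron-demand hetero-Diels–Alder reactions of o-quinones with enamines or ketene enolates.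

Step 2
Reactants: 5 (2S,3S)-3-(4-hydroxy-3,5-dimethoxyphenyl)-8-methoxy-2-methyl-2,3-dihydro-1,4-benzodioxine-6-carbaldehyde
Product: 6 (2S,3S)-8-methoxy-2-methyl-3-(3,4,5-trimethoxyphenyl)-2,3-dihydro-1,4-benzodioxine-6-carbaldehyde
Conditions: MeI (1.5 equiv), K2CO3 (1.5 equiv), DMF, 0 °C to rt, 4 h
Reagents that add atoms: iodomethane (MeI), CI
Why: Williamson-type SN2 O-methylation of the only acidic OH leaves aldehyde, acetal-free dioxane ring and both stereocentres untouched, and even a transient phenolate/quinone methide opening could only touch C3 and recloses to the favoured trans isomer while C2 keeps the absolute configuration.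

Step 3
Reactants: 6 (2S,3S)-8-methoxy-2-methyl-3-(3,4,5-trimethoxyphenyl)-2,3-dihydro-1,4-benzodioxine-6-carbaldehyde
Product: 7 (E)-3-[(2S,3S)-8-methoxy-2-methyl-3-(3,4,5-trimethoxyphenyl)-2,3-dihydro-1,4-benzodioxin-6-yl]prop-2-enal
Conditions: Ph3P=CHCHO (1.2 equiv), toluene, 90 °C, 16 h
Reagents that add atoms: (triphenylphosphoranylidene)acetaldehyde, O=CC=P(c1ccccc1)(c1ccccc1)c1ccccc1
Why: Wittig olefination with a stabilised formyl ylide gives the E-enal under neutral conditions, as it does with 3,4,5-trialkoxybenzaldehydes, and neither stereocentre is involved because the fully etherified benzodioxane has no pathway to a quinone methide.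

## Compound list
1 | 5-hydroxyvanillin (3,4-dihydroxy-5-methoxybenzaldehyde) | COc1cc(C=O)cc(O)c1O | starting material
2 | (E)-4-propenylsyringol (2,6-dimethoxy-4-[(E)-prop-1-enyl]phenol) | C/C=C/c1cc(OC)c(O)c(OC)c1 | starting material
3 | 5-methoxy-3,4-dioxocyclohexa-1,5-diene-1-carbaldehyde (o-quinone of 1) | COC1=CC(C=O)=CC(=O)C1=O | intermediate
4 | 3-hydroxy-5-methoxy-4-{[(2S)-1-(3,5-dimethoxy-4-oxocyclohexa-2,5-dien-1-ylidene)propan-2-yl]oxy}benzaldehyde (p-quinone methide) | C[C@H](Oc1c(O)cc(C=O)cc1OC)C=C1C=C(OC)C(=O)C(OC)=C1 | intermediate
5 | (2S,3S)-3-(4-hydroxy-3,5-dimethoxyphenyl)-8-methoxy-2-methyl-2,3-dihydro-1,4-benzodioxine-6-carbaldehyde (trans) | COc1cc([C@@H]2Oc3cc(C=O)cc(OC)c3O[C@H]2C)cc(OC)c1O | intermediate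
6 | (2S,3S)-8-methoxy-2-methyl-3-(3,4,5-trimethoxyphenyl)-2,3-dihydro-1,4-benzodioxine-6-carbaldehyde (trans) | COc1cc([C@@H]2Oc3cc(C=O)cc(OC)c3O[C@H]2C)cc(OC)c1OC | intermediate
7 | (E)-3-[(2S,3S)-8-methoxy-2-methyl-3-(3,4,5-trimethoxyphenyl)-2,3-dihydro-1,4-benzodioxin-6-yl]prop-2-enal | COc1cc([C@@H]2Oc3cc(/C=C/C=O)cc(OC)c3O[C@H]2C)cc(OC)c1OC | target

## Count and risks
Total step count: 3. Longest linear sequence: 3.

**Step 1 (highest risk).**
- The open points are periselectivity (hetero-diene addition against carbodiene addition or C–C coupling), a racemic background electron transfer between 3 and 2, and the lability of 3.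
- The level and sense of induction are also unknown. The sense must be checked by CD or optical rotation on 6 or 7, and both enantiomers of the acid are equally available. A modest ee can be raised by recrystallising 6.
- The fallback sets out from 1 and 2 and comes back at 5. Both phenols are stirred together with Ag2O (2.5 equiv) in toluene/acetone at room temperature. This is the long-known heterogeneous radical cross-coupling, and it gives the trans-benzodioxane as a racemate. The racemate is 5 together with (2R,3R)-3-(4-hydroxy-3,5-dimethoxyphenyl)-8-methoxy-2-methyl-2,3-dihydro-1,4-benzodioxine-6-carbaldehyde F1.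
- The two enantiomers are separated by preparative supercritical-fluid chromatography on an amylose tris(3,5-dimethylphenylcarbamate) phase. The absolute configuration then comes from resolution and not from catalysis.

**Step 3.**
- The electron-rich aldehyde reacts slowly, and the product enal can take up a second ylide to give the dienal.
- The fallback sets out from 6 and comes back at 7. Horner–Wadsworth–Emmons olefination with triethyl phosphonoacetate (LiCl, DBU, MeCN, rt) gives ethyl (E)-3-[(2S,3S)-8-methoxy-2-methyl-3-(3,4,5-trimethoxyphenyl)-2,3-dihydro-1,4-benzodioxin-6-yl]prop-2-enoate F2.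
- Reduction with i-Bu2AlH (2.2 equiv, CH2Cl2, −78 °C) gives (E)-3-[(2S,3S)-8-methoxy-2-methyl-3-(3,4,5-trimethoxyphenyl)-2,3-dihydro-1,4-benzodioxin-6-yl]prop-2-en-1-ol F3. MnO2 (CH2Cl2, rt) then oxidises the allylic alcohol to 7.
- The ester level cannot over-homologate.

**Step 2.**
- The phenolate of a p-hydroxybenzyl aryl ether can expel O3' and open to the quinone methide. That would lead to C3 epimers or to methylation of the freed O3'.
- The fallback sets out from 5 and comes back at 6. It is a Mitsunobu etherification with methanol (PPh3, DIAD, THF, 0 °C to rt).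
- This is a redox condensation in which methanol, activated as a methoxyphosphonium ion, is the methyl source. No base or free phenolate is present, so the quinone methide channel is closed. It makes no compound outside the list (F0).

## Further compounds
F1 | step 1 | (2R,3R)-3-(4-hydroxy-3,5-dimethoxyphenyl)-8-methoxy-2-methyl-2,3-dihydro-1,4-benzodioxine-6-carbaldehyde | COc1cc([C@H]2Oc3cc(C=O)cc(OC)c3O[C@@H]2C)cc(OC)c1O
F0 | step 2 | none | none
F2 | step 3 | ethyl (E)-3-[(2S,3S)-8-methoxy-2-methyl-3-(3,4,5-trimethoxyphenyl)-2,3-dihydro-1,4-benzodioxin-6-yl]prop-2-enoate | COc1cc([C@@H]2Oc3cc(/C=C/C(=O)OCC)cc(OC)c3O[C@H]2C)cc(OC)c1OC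
F3 | step 3 | (E)-3-[(2S,3S)-8-methoxy-2-methyl-3-(3,4,5-trimethoxyphenyl)-2,3-dihydro-1,4-benzodioxin-6-yl]prop-2-en-1-ol | COc1cc([C@@H]2Oc3cc(/C=C/CO)cc(OC)c3O[C@H]2C)cc(OC)c1OC
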